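**Retrosynthetic overview**

1. Target ⇐ (13E)-labd-13-ene-8α,15,19-triol (diacetylation, then methanolysis of the unhindered C15 acetate) ⇐ 8α-hydroxy C13 methyl ketone (Horner–Wadsworth–Emmons builds C13=C14, reduction gives C15–OH) ⇐ 19-silyloxy δ-lactone (C13–O–C8) by MeLi.
2. Key disconnection: 3β-hydroxy-19-silyloxy δ-lactone ⇐ acyclic epoxy diene tert-butyl ester. One cation–olefin cascade forms C4–C5, C10–C9 and O–C8 (ring A, then ring B, then the lactone ring) and sets C4, C5, C10, C9 and C8, all five stereocentres of the target.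
3. Feature used: the axial C19 CH2O on quaternary C4 (syn to the C20 methyl on C10) is the (Z)-hydroxymethyl of the terminal alkene, and the same allylic alcohol directs the Sharpless epoxidation. The 8α-O/9β-chain pair is the (E)-C8=C9 alkene plus its tethered carboxyl.
4. The C3 oxygen left by the epoxide initiator is deleted by Barton–McCombie deoxygenation.
5. Acyclic precursor ⇐ (Z)-allylic alcohol (Still–Gennari, DIBAL-H) ⇐ trisnor aldehyde ⇐ tert-butyl farnesylacetate ⇐ (2E,6E)-farnesyl bromide + tert-butyl acetate.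

Key step: step 8

Assumption: labdane numbering (C1–C20) and α/β descriptors are used for the ring compounds; the target is read as the normal-series labdane with 4β (axial) CH2OAc, 8α-OH and a 13E alkene.

**Route**

Step 1
Reactants: 1 (2E,6E)-farnesyl bromide; 2 tert-butyl acetate
Product: 3 tert-butyl (4E,8E)-5,9,13-trimethyltetradeca-4,8,12-trienoate
Conditions: 2, LDA, THF, −78 °C; then 1, DMPU, −78 → 0 °C
Reagents that add atoms: none
Why: SN2 alkylation of the lithium ester enolate by the primary allylic bromide should give the chain-extended ester; no stereocentre is formed and both E alkenes are untouched.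

Step 2
Reactants: 3
Product: 5 racemic tert-butyl (4E,8E)-11-(3,3-dimethyloxiran-2-yl)-5,9-dimethylundeca-4,8-dienoate, via bromohydrin 4 (not isolated)
Conditions: NBS, THF/H2O, 0 °C; then K2CO3, MeOH, rt
Reagents that add atoms: water, O; N-bromosuccinimide, O=C1CCC(=O)N1Br (its bromine is carried only by 4)
Why: Terminal-selective bromohydrin formation of the polyene in aqueous THF, followed by base-induced ring closure, should give the terminal epoxide; its stereocentre is irrelevant because it is destroyed in step 3.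

Step 3
Reactants: 5
Product: 6 tert-butyl (4E,8E)-5,9-dimethyl-12-oxododeca-4,8-dienoate
Conditions: H5IO6, THF/Et2O, 0 °C
Reagents that add atoms: none
Why: Periodic acid cleavage of the epoxide (hydrolysis, then glycol scission) should give the trisnor aldehyde and acetone without touching the trisubstituted alkenes or the tert-butyl ester.

Step 4
Reactants: 6
Product: 7 14-tert-butyl 1-ethyl (2Z,6E,10E)-2,6,10-trimethyltetradeca-2,6,10-trienedioate
Conditions: KHMDS, 18-crown-6, THF, −78 °C
Reagents that add atoms: ethyl 2-[bis(2,2,2-trifluoroethoxy)phosphoryl]propanoate, CCOC(=O)C(C)P(=O)(OCC(F)(F)F)OCC(F)(F)F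
Why: The Still–Gennari variant of the Horner–Wadsworth–Emmons reaction should give the (Z)-α-methyl enoate under kinetic control, which places the future C19 carbon cis to the chain.

Step 5
Reactants: 7
Product: 8 tert-butyl (4E,8E,12Z)-14-hydroxy-5,9,13-trimethyltetradeca-4,8,12-trienoate
Conditions: DIBAL-H (2.2 equiv), CH2Cl2, −78 °C
Reagents that add atoms: none
Why: DIBAL-H 1,2-reduction of the conjugated ethyl ester at −78 °C should leave the hindered tert-butyl ester, which reacts much more slowly, and keeps the Z geometry.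

Step 6
Reactants: 8
Product: 9 tert-butyl (4E,8E)-11-[(2S,3R)-3-(hydroxymethyl)-3-methyloxiran-2-yl]-5,9-dimethylundeca-4,8-dienoate
Conditions: Ti(OiPr)4 (10 mol%), D-(−)-diethyl tartrate (12 mol%), TBHP, 4 Å MS, CH2Cl2, −20 °C
Reagents that add atoms: tert-butyl hydroperoxide, CC(C)(C)OO
Why: Sharpless asymmetric epoxidation acts only on the allylic alcohol; D-(−)-DET should deliver oxygen to the face opposite to the one L-(+)-DET uses with nerol-type (Z)-allylic alcohols, making the chain-bearing epoxide carbon (labdane C3) S and the quaternary one (C4) R.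

Step 7
Reactants: 9
Product: 10 tert-butyl (4E,8E)-11-[(2S,3R)-3-{[tert-butyl(diphenyl)silyl]oxymethyl}-3-methyloxiran-2-yl]-5,9-dimethylundeca-4,8-dienoate
Conditions: TBDPSCl, imidazole, CH2Cl2, 0 °C → rt
Reagents that add atoms: tert-butyl(chloro)diphenylsilane, CC(C)(C)[Si](Cl)(c1ccccc1)c1ccccc1
Why: Silylation of the primary alcohol gives a bulky, non-participating ether, so that no neighbouring acyl group can open the epoxide in step 8.

Step 8
Reactants: 10
Product: 11 19-[tert-butyl(diphenyl)silyl]oxy-3β-hydroxy-14,15,16-trinorlabdan-13,8α-olide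
Conditions: MeAlCl2 (2 equiv), CH2Cl2, −78 °C; then H2O
Reagents that add atoms: none
Why: MeAlCl2 activates the epoxide, the C5=C10 alkene opens it at the tertiary carbon C4 from the back side (6-endo closure of ring A through a chair, inversion at C4), the C10 cation is taken up by the C8=C9 alkene (6-endo closure of ring B, second chair), and the C8 cation is captured by the ester carbonyl oxygen (six-membered lactone closure, loss of isobutene). The reaction type is the Lewis-acid, epoxide-initiated cation–olefin polycyclisation with oxygen termination; the closest known cases are epoxy-polyene bicyclisations of farnesyl-derived substrates and the acid-induced lactonising cyclisation of farnesylacetic acid. C4 is controlled by the Z geometry of the former alkene: the substituent cis to the chain (CH2OSi) ends axial (β, C19) and the methyl equatorial, and the inductively destabilised cation next to the siloxymethyl group should keep the opening concerted so that this relation is not lost. C5 and C10 (trans ring fusion) follow from the E C5=C10 geometry in the chair–chair fold; C9 and C8 follow from anti addition across the E C8=C9 alkene (side chain equatorial, oxygen on the α face, methyl axial); the absolute sense of all five comes from the epoxide carbon C3 (S, oxygen equatorial). The selectivity needed is C–C bond formation at C4 in preference to a 1,2-hydride shift from the CH2OSi carbon or proton loss from the C10/C8 cations; the pre-organised trisubstituted alkene, the low temperature and the intramolecular carboxyl trap are relied on for this.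

Step 9
Reactants: 11
Product: 12 19-[tert-butyl(diphenyl)silyl]oxy-3β-(phenoxycarbonothioyl)oxy-14,15,16-trinorlabdan-13,8α-olide
Conditions: PhOC(S)Cl, pyridine, DMAP (cat.), CH2Cl2, rt
Reagents that add atoms: O-phenyl chlorothionoformate, S=C(Cl)Oc1ccccc1
Why: DMAP-catalysed thioacylation of the only free (secondary, equatorial) hydroxyl prepares the Barton–McCombie substrate with retention at C3.

Step 10
Reactants: 12
Product: 13 19-[tert-butyl(diphenyl)silyl]oxy-14,15,16-trinorlabdan-13,8α-olide
Conditions: Bu3SnH, AIBN (cat.), toluene, 100 °C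
Reagents that add atoms: none
Why: Barton–McCombie deoxygenation (stannyl radical adds to C=S, the C3–O bond fragments, the secondary radical takes up hydrogen) turns C3 into CH2; no stereocentre is involved and the lactone and silyl ether are inert.

Step 11
Reactants: 13
Product: 14 19-[tert-butyl(diphenyl)silyl]oxy-8α-hydroxy-14,15-dinorlabdan-13-one
Conditions: MeLi (1.1 equiv), Et2O/THF, −78 °C; then H2O
Reagents that add atoms: methyllithium, [Li]C
Why: Addition of one equivalent of methyllithium to the δ-lactone should stop at the lithium hemiketal, which gives the 8α-hydroxy methyl ketone (in equilibrium with its lactol) on work-up; the C8–O bond is not broken, so C8 is retained.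

Step 12
Reactants: 14
Product: 15 ethyl (13E)-19-[tert-butyl(diphenyl)silyl]oxy-8α-hydroxylabd-13-en-15-oate
Conditions: (EtO)2P(O)CH2CO2Et, NaH, THF, 0 °C → reflux
Reagents that add atoms: triethyl phosphonoacetate, CCOC(=O)CP(=O)(OCC)OCC
Why: Horner–Wadsworth–Emmons olefination of the methyl ketone should favour the (E)-trisubstituted enoate (ester trans to the larger C12 substituent); the minor Z isomer is to be removed by chromatography.

Step 13
Reactants: 15
Product: 16 (13E)-19-[tert-butyl(diphenyl)silyl]oxylabd-13-ene-8α,15-diol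
Conditions: DIBAL-H (3.5 equiv), CH2Cl2, −78 → 0 °C
Reagents that add atoms: none
Why: DIBAL-H 1,2-reduction of the enoate gives the allylic alcohol with the E geometry kept; the silyl ether and the tertiary alcohol are stable.

Step 14
Reactants: 16
Product: 17 (13E)-labd-13-ene-8α,15,19-triol
Conditions: TBAF, THF, rt → 50 °C
Reagents that add atoms: none
Why: Fluoride-induced cleavage of the neopentyl-type silyl ether frees the C19 alcohol without affecting the allylic alcohol or the alkene.

Step 15
Reactants: 17
Product: 18 (13E)-8α-hydroxylabd-13-ene-15,19-diyl diacetate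
Conditions: Ac2O, pyridine, DMAP (cat.), CH2Cl2, 0 °C → rt
Reagents that add atoms: acetic anhydride, CC(=O)OC(C)=O
Why: Acetylation takes both primary alcohols, while the hindered tertiary 8α-hydroxyl (flanked by C9 and the axial C17 methyl) should stay free.

Step 16
Reactants: 18
Product: 19 (13E)-8α,15-dihydroxylabd-13-en-19-yl acetate (target)
Conditions: K2CO3 (cat.), MeOH, 0 °C, stopped at mono-deacetylation
Reagents that add atoms: none
Why: Base-catalysed transesterification should cleave the unhindered primary allylic C15 acetate much faster than the axial, neopentyl-type C19 acetate (1,3-diaxial to the C20 methyl), leaving the target monoacetate.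

**Compound list**

1 | (2E,6E)-farnesyl bromide | CC(C)=CCC/C(C)=C/CC/C(C)=C/CBr | starting material
2 | tert-butyl acetate | CC(=O)OC(C)(C)C | starting material
3 | tert-butyl (4E,8E)-5,9,13-trimethyltetradeca-4,8,12-trienoate | CC(C)=CCC/C(C)=C/CC/C(C)=C/CCC(=O)OC(C)(C)C | intermediate
4 | tert-butyl (4E,8E)-12-bromo-13-hydroxy-5,9,13-trimethyltetradeca-4,8-dienoate (bromohydrin, racemic) | CC(C)(O)C(Br)CC/C(C)=C/CC/C(C)=C/CCC(=O)OC(C)(C)C | intermediate (not isolated)
5 | tert-butyl (4E,8E)-11-(3,3-dimethyloxiran-2-yl)-5,9-dimethylundeca-4,8-dienoate (racemic) | CC1(C)OC1CC/C(C)=C/CC/C(C)=C/CCC(=O)OC(C)(C)C | intermediate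
6 | tert-butyl (4E,8E)-5,9-dimethyl-12-oxododeca-4,8-dienoate | O=CCC/C(C)=C/CC/C(C)=C/CCC(=O)OC(C)(C)C | intermediate
7 | 14-tert-butyl 1-ethyl (2Z,6E,10E)-2,6,10-trimethyltetradeca-2,6,10-trienedioate | CCOC(=O)/C(C)=C\CC/C(C)=C/CC/C(C)=C/CCC(=O)OC(C)(C)C | intermediate
8 | tert-butyl (4E,8E,12Z)-14-hydroxy-5,9,13-trimethyltetradeca-4,8,12-trienoate | OC/C(C)=C\CC/C(C)=C/CC/C(C)=C/CCC(=O)OC(C)(C)C | intermediate
9 | tert-butyl (4E,8E)-11-[(2S,3R)-3-(hydroxymethyl)-3-methyloxiran-2-yl]-5,9-dimethylundeca-4,8-dienoate | CC(C)(C)OC(=O)CC/C=C(\C)CC/C=C(\C)CC[C@@H]1O[C@]1(C)CO | intermediate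
10 | tert-butyl (4E,8E)-11-[(2S,3R)-3-{[tert-butyl(diphenyl)silyl]oxymethyl}-3-methyloxiran-2-yl]-5,9-dimethylundeca-4,8-dienoate | CC(C)(C)OC(=O)CC/C=C(\C)CC/C=C(\C)CC[C@@H]1O[C@]1(C)CO[Si](c1ccccc1)(c1ccccc1)C(C)(C)C | intermediate
11 | 19-[tert-butyl(diphenyl)silyl]oxy-3β-hydroxy-14,15,16-trinorlabdan-13,8α-olide (trans-decalin δ-lactone: 4α-CH3, 4β-CH2OSi, 5α-H, 8β-CH3, 9α-H, 10β-CH3) | CC(C)(C)[Si](c1ccccc1)(c1ccccc1)OC[C@@]1(C)[C@@H](O)CC[C@]2(C)[C@@H](CCC(=O)O3)[C@@]3(C)CC[C@@H]12 | intermediate
12 | 3-O-(phenoxycarbonothioyl) derivative of 11 | CC(C)(C)[Si](c1ccccc1)(c1ccccc1)OC[C@@]1(C)[C@@H](OC(=S)Oc4ccccc4)CC[C@]2(C)[C@@H](CCC(=O)O3)[C@@]3(C)CC[C@@H]12 | intermediate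
13 | 19-[tert-butyl(diphenyl)silyl]oxy-14,15,16-trinorlabdan-13,8α-olide | CC(C)(C)[Si](c1ccccc1)(c1ccccc1)OC[C@@]1(C)CCC[C@]2(C)[C@@H](CCC(=O)O3)[C@@]3(C)CC[C@@H]12 | intermediate
14 | 19-[tert-butyl(diphenyl)silyl]oxy-8α-hydroxy-14,15-dinorlabdan-13-one | CC(C)(C)[Si](c1ccccc1)(c1ccccc1)OC[C@@]1(C)CCC[C@]2(C)[C@@H](CCC(C)=O)[C@](C)(O)CC[C@@H]12 | intermediate
15 | ethyl (13E)-19-[tert-butyl(diphenyl)silyl]oxy-8α-hydroxylabd-13-en-15-oate | CC(C)(C)[Si](c1ccccc1)(c1ccccc1)OC[C@@]1(C)CCC[C@]2(C)[C@@H](CC/C(C)=C/C(=O)OCC)[C@](C)(O)CC[C@@H]12 | intermediate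
16 | (13E)-19-[tert-butyl(diphenyl)silyl]oxylabd-13-ene-8α,15-diol | CC(C)(C)[Si](c1ccccc1)(c1ccccc1)OC[C@@]1(C)CCC[C@]2(C)[C@@H](CC/C(C)=C/CO)[C@](C)(O)CC[C@@H]12 | intermediate
17 | (13E)-labd-13-ene-8α,15,19-triol | OC[C@@]1(C)CCC[C@]2(C)[C@@H](CC/C(C)=C/CO)[C@](C)(O)CC[C@@H]12 | intermediate
18 | (13E)-8α-hydroxylabd-13-ene-15,19-diyl diacetate | CC(=O)OC[C@@]1(C)CCC[C@]2(C)[C@@H](CC/C(C)=C/COC(C)=O)[C@](C)(O)CC[C@@H]12 | intermediate
19 | (13E)-8α,15-dihydroxylabd-13-en-19-yl acetate | CC(=O)OC[C@@]1(C)CCC[C@]2(C)[C@@H](CC/C(C)=C/CO)[C@](C)(O)CC[C@@H]12 | target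

**Step count and risks**

Total step count: 16. Longest linear sequence: 16 steps (from 1).

Steps most likely to fail:

1. Step 8. The activated epoxide may be diverted by a 1,2-hydride shift from the siloxymethyl carbon to C4 (semipinacol-type rearrangement to an aldehyde), or the cascade may end early by proton loss from the C10 or C8 cation before ring B or the lactone closes. The fallback sets out from 6 and comes back at 17. It carries C19 as an ester and closes the rings by an oxidative radical cascade, so that no cation has to form next to an oxygenated carbon. Sc(OTf)3-catalysed Roskamp homologation of 6 with ethyl 2-diazopropanoate should give 14-tert-butyl 1-ethyl (6E,10E)-2,6,10-trimethyl-3-oxotetradeca-6,10-dienedioate F1. Mn(OAc)3/Cu(OAc)2 in AcOH (oxidative radical bicyclisation of the α-methyl β-keto ester, a mode that in the podocarpane series places the ester axial at C4 and ends in the exocyclic alkene) should give the racemic bicyclic keto diester F2. TFA should then cleave the tert-butyl ester and close the δ-lactone on C8 from the α face to give the keto lactone ester F3. Ethane-1,2-dithiol/BF3·OEt2 gives the dithiolane F4, and Raney nickel removes the sulfur to leave the 3-deoxy lactone ester F5. MeLi at −78 °C should add to the lactone only, the axial C19 ester being shielded, to give the hydroxy ketone ester F6. Olefination as in step 12 gives the diester F7, and LiAlH4 reduces both esters to racemic 17, which is resolved by chromatography on a chiral stationary phase and re-enters the route at 17.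

2. Step 12. The ketone rests largely as its cyclic hemiketal, so olefination may be slow, and E/Z control at C13=C14 may be incomplete. The fallback sets out from 13 and comes back at 16, and builds the alkene by carbometalation instead of carbonyl olefination. DIBAL-H (1 equiv, −78 °C) should reduce 13 to the lactol F8; the Ohira–Bestmann reagent with K2CO3 in MeOH should convert its open hydroxy aldehyde form into the terminal alkyne F9; Negishi zirconium-catalysed carboalumination (Me3Al, Cp2ZrCl2, CH2Cl2), then n-BuLi and paraformaldehyde, should give 16 with the E geometry fixed by syn addition of methyl and aluminium.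

3. Step 16. The rate difference between the two acetates may be too small, so that methanolysis runs on to the triol or stops short. The fallback sets out from 17 and comes back at 19, and tells the two primary alcohols apart by oxidation state instead of by ester lability. MnO2 in CH2Cl2 should oxidise only the allylic alcohol to the dihydroxy enal F10; Ac2O/pyridine then acetylates the one remaining primary alcohol (C19) to give the acetoxy enal F11; NaBH4/CeCl3 in MeOH at 0 °C reduces the enal without touching the acetate and gives 19.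

**Further compounds**

F1 | step 8 | 14-tert-butyl 1-ethyl (6E,10E)-2,6,10-trimethyl-3-oxotetradeca-6,10-dienedioate | CCOC(=O)C(C)C(=O)CC/C(C)=C/CC/C(C)=C/CCC(=O)OC(C)(C)C
F2 | step 8 | rac-13-tert-butyl 19-ethyl 3-oxo-14,15,16-trinorlabd-8(17)-ene-13,19-dioate (one enantiomer drawn) | CCOC(=O)[C@@]1(C)C(=O)CC[C@]2(C)[C@@H](CCC(=O)OC(C)(C)C)C(=C)CC[C@@H]12
F3 | step 8 | rac-ethyl 3-oxo-14,15,16-trinorlabdan-13,8α-olid-19-oate (one enantiomer drawn) | CCOC(=O)[C@@]1(C)C(=O)CC[C@]2(C)[C@@H](CCC(=O)O3)[C@@]3(C)CC[C@@H]12
F4 | step 8 | rac-3,3-(ethane-1,2-diyldisulfanediyl) derivative of F3 (dithiolane, one enantiomer drawn) | CCOC(=O)[C@@]1(C)C4(SCCS4)CC[C@]2(C)[C@@H](CCC(=O)O3)[C@@]3(C)CC[C@@H]12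
F5 | step 8 | rac-ethyl 14,15,16-trinorlabdan-13,8α-olid-19-oate (one enantiomer drawn) | CCOC(=O)[C@@]1(C)CCC[C@]2(C)[C@@H](CCC(=O)O3)[C@@]3(C)CC[C@@H]12
F6 | step 8 | rac-ethyl 8α-hydroxy-13-oxo-14,15-dinorlabdan-19-oate (one enantiomer drawn) | CCOC(=O)[C@@]1(C)CCC[C@]2(C)[C@@H](CCC(C)=O)[C@](C)(O)CC[C@@H]12
F7 | step 8 | rac-diethyl (13E)-8α-hydroxylabd-13-ene-15,19-dioate (one enantiomer drawn) | CCOC(=O)[C@@]1(C)CCC[C@]2(C)[C@@H](CC/C(C)=C/C(=O)OCC)[C@](C)(O)CC[C@@H]12
F8 | step 12 | 19-[tert-butyl(diphenyl)silyl]oxy-8α,13-epoxy-14,15,16-trinorlabdan-13-ol (lactol, anomers) | CC(C)(C)[Si](c1ccccc1)(c1ccccc1)OC[C@@]1(C)CCC[C@]2(C)[C@@H](CCC(O)O3)[C@@]3(C)CC[C@@H]12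
F9 | step 12 | 19-[tert-butyl(diphenyl)silyl]oxy-15,16-dinorlabd-13-yn-8α-ol | CC(C)(C)[Si](c1ccccc1)(c1ccccc1)OC[C@@]1(C)CCC[C@]2(C)[C@@H](CCC#C)[C@](C)(O)CC[C@@H]12
F10 | step 16 | (13E)-8α,19-dihydroxylabd-13-en-15-al | OC[C@@]1(C)CCC[C@]2(C)[C@@H](CC/C(C)=C/C=O)[C@](C)(O)CC[C@@H]12
F11 | step 16 | (13E)-8α-hydroxy-15-oxolabd-13-en-19-yl acetate | CC(=O)OC[C@@]1(C)CCC[C@]2(C)[C@@H](CC/C(C)=C/C=O)[C@](C)(O)CC[C@@H]12
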